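- The question is which species holds most of the E charged in the flask at 6.0 h, and how much, so the first thing to reckon is what E itself keeps.

in all of them: E 15 mM

| flask | G | remark | time |
|---|---|---|---|
| noon | 5 equiv | run made earlier |  |
| flask | 2.50 equiv |  | 6.0 h |

noon run (percent of the E charged)

| time / min | J / % | E / % | X / % | L / % | Z / % | Q / % |
|---|---|---|---|---|---|---|
| 6.00 | 3 | 96 | 2 | 0 | 0 | 1 |
| 10.0 | 3 | 95 | 0 | 3 | 2 | 1 |
| 15.0 | 4 | 93 | 1 | 3 | 1 | 1 |
| 25.0 | 9 | 89 | 0 | 0 | 1 | 0 |
| 40.0 | 15 | 81 | 1 | 0 | 0 | 4 |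
| 80.0 | 22 | 64 | 6 | 0 | 1 | 10 |

(each reading ± 1.5 percentage points)

- the species that holds most of what was charged as E, at 6.0 h (X / E / Z / L / Q / J)
- the largest share itself, whichever of these holds it, in percent of the E charged



- Call k the first-order loss constant of E in the noon run; from the E reading at 80.0 min, k is 0.00558 min⁻¹.
- A second way sums the products at that time, 39.0%, and gives 0.00618 min⁻¹, faster than the first.
- The two part by 3 percentage points, less than the 3.4 points scatter of a sum of 5 readings, so they agree within that scatter and neither is shown to be wrong; the single E reading is kept for its smaller scatter of 1.5 points.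
- The noon run holds one charge of G and cannot show an order in G, so zero order in G is the zero of the scale: this reckoning puts E in the flask at 13.4% at 6.0 h.
- First order in G, with the flask at half the noon equivalents, gives 36.6%.
- This reckoning commits to the zero of the scale, and so to J, the largest product at the last noon reading.
- The forecast names E at 40%, above this reckoning's figure for E, and grants that “the order in G is unknown”.

    G + X → D (k = 5.00 × 10⁻⁴ M⁻¹ s⁻¹)
    G + J ⇌ X (K = 110 M⁻¹, k = 0.00190 M⁻¹ s⁻¹)
    E → J (k = 7.30 × 10⁻⁵ s⁻¹)
    J ⇌ Z (K = 5.30, k = 1.40 × 10⁻⁵ s⁻¹)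
    E → Q (k = 1.50 × 10⁻⁵ s⁻¹)
    Z → Q (k = 9.50 × 10⁻⁵ s⁻¹)
    X → L (k = 6.80 × 10⁻⁵ s⁻¹)

- The flask gives J at 28.4%, with E at 14.9%. Neither step that consumes E contains G, and at the start E goes to J 4.9 times as fast as to Q. The constant k, carried to the neighbouring flask read at 15 h, puts E at 0.659%, and that flask holds 0.863%.

The readings come from a simulation for an exercise.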